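## Structural features

The target is a bicycle: a cyclohexane (C3a, C4, C5, C6, C7, C7a) fused across the C3a–C7a bond to a butenolide (O1, C2, C3, C3a, C7a), with the C3=C3a double bond exocyclic to the carbocycle. C3a lies between two fully substituted carbons, the gem-dimethyl carbon C4 and the oxygen-bearing C7a, which also carries a methyl group. There are only two stereocentres, C6 (S, palmitate) and C7a (R, lactone oxygen); they are 1,3-related across C7 rather than adjacent, and the acyloxy group is cis to the C7a methyl, so it is axial and syn to an axial C4 methyl. The fragile groups are the secondary fatty ester (hydrolysis, transesterification, elimination under base), the tertiary allylic C7a–O bond and the conjugated lactone. The real difficulty is the 1,3-relationship and not the ring system: a reaction that creates C7a on a preformed ring is governed by conformation and tends to leave the C6 oxygen equatorial, which is the 6-epi series. The key step exploits the fact that the C4–C3a bond joins a carbon that can be a tertiary radical (C4) to the β-carbon of an unsaturated ester (C3a). Formed last, from an open chain, it closes the cyclohexane without touching C6 or C7a, so both can be set beforehand by reagent-controlled acyclic reactions.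

## Logic of the disconnections

13 to 12. The acyl–oxygen bond O1–C2 of the lactone is cut. A tertiary hydroxyl held cis to an ester across an exocyclic double bond closes to a butenolide almost by itself, so this removes one ring at no cost and exposes the alkylidene acetate that a radical conjugate addition to an ynoate produces. The demand is geometric: only the Z geometry of 12 can close, so any material with the opposite alkene geometry must be channelled into 12. Because C3a is flanked by two carbons without hydrogen, excitation of the enoate can only rotate the double bond, and ring closure then removes 12 irreversibly.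

12 to 11. The C4–C3a bond is cut (the key disconnection). C4 is the site of a tertiary radical born from an isopropenyl group and C3a is the β-carbon of an unsaturated ester. The cut turns the ring into an open chain in which C6 and C7a are ordinary acyclic carbinol carbons. The forward step must deliver a hydrogen atom to the alkene and not to the alkyne, close the six-membered ring before the radical is reduced, and tolerate a free tertiary alcohol and a fatty ester. It creates no stereocentre and must leave the two existing ones alone.

11 to 10. The C2–C3 bond between the carboxyl carbon and the alkyne is cut, leaving a terminal alkyne. The ynoate is the most electrophilic and base-sensitive function of the chain; introducing it last keeps it away from the organomagnesium reagent, the one-electron reductant and the hydride used earlier. The forward carbonylation must act on the alkyne C–H bond in the presence of an alkene, a tertiary propargylic alcohol and an ester, without strong base.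

10 to 8 and 9. The bond between the C6 oxygen and the acyl carbon is cut. Installing the final acyl group at the diol stage makes it its own protecting group and prevents the C6 oxygen from adding to the ynoate once that exists. The forward acylation must distinguish a secondary from a tertiary hydroxyl, which is a large rate difference.

8 to 7. The C6–H bond is cut (carbinol to ketone). In a β-hydroxy ketone the C7a hydroxyl can dictate the face of hydride attack through a cyclic boron chelate, so C6 is derived from C7a. The forward reduction must be syn-selective in the sense defined by the C7a methyl group; it rests on ethynyl being the smaller of the two substituents on the chelate ring.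

7 to 6. A C7–H bond is exchanged for a C7–O bond, making the tertiary carbinol one end of an α,β-epoxy ketone. This turns C7a into an enantioselective epoxidation problem. The forward opening must break only the C–O bond α to the carbonyl and protonate the enolate before elimination or retro-aldol cleavage.

6 to 5 to 3 and 4. After adjustment of the oxidation level at C6, the C5–C6 bond is cut. The chain divides into a six-carbon epoxy aldehyde and a four-carbon allylmetal carrying the future C4 and both of its methyl carbons. The addition must be faster than deprotonation of the alkyne. Its diastereoselectivity is irrelevant because the carbinol is reoxidized, but that oxidation must not move the double bond into conjugation.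

3 to 2 to 1. After return to the alcohol oxidation level, the two epoxide C–O bonds (at C7 and C7a) are cut, which leads to 1, an achiral compound. The allylic hydroxyl is the handle for a Ti(OiPr)4–tartrate epoxidation in which the tartrate alone decides the face. The E geometry of 1 together with the L-(+) tartrate is required for the 7aR configuration.

## Other disconnections considered

Alternative 1: The cut is the O1–C7a bond, with the carbocycle traced back to an aromatic ring. 2-(4-Hydroxy-2,6-dimethylphenyl)acetic acid A1 would be oxidized in methanol with PhI(OAc)2 to the prochiral dienone acid A2, 2-(1-methoxy-2,6-dimethyl-4-oxocyclohexa-2,5-dien-1-yl)acetic acid. A chiral bifunctional amine–thiourea catalyst would then steer the carboxylic acid onto one of the two enantiotopic, methyl-bearing β-carbons to give the cis-fused lactone A3, (3aR,7aR)-3a-methoxy-4,7a-dimethyl-3,3a,7,7a-tetrahydrobenzofuran-2,6-dione. Conjugate addition of Me2CuLi to the remaining enone would add the second C4 methyl, and base would expel the C3a methoxide to give the butenolide ketone A4, (7aR)-4,4,7a-trimethyl-4,5,7,7a-tetrahydrobenzofuran-2,6-dione. Hydride reduction at C6 and acylation with 9 would lead to 13.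
- In its favour: the starting material is flat and cheap, the only asymmetric step is catalytic, and the tether guarantees the cis ring fusion. The methoxy group is useful, since its elimination places the C3=C3a double bond with no geometry question; on this point the alternative is the better plan. The last reduction is biased the right way, because hydride should approach C6 anti to the axial methyls on C4 and C7a. At about six steps from A1 it is at least the equal of the chosen plan in length.
- Against it here: the oxygen nucleophile must add to a β,β-disubstituted enone carbon to form a fully substituted C–O bond. Such additions of carboxylic acids are slow and reversible, and high enantioselectivity at a methyl-bearing terminus is not assured for this catalyst class. A1 may lose CO2 during the oxidation, and the cuprate must build a quaternary carbon next to a quaternary carbon.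
- Comparison: the chosen plan fixes C7a by a tartrate-controlled epoxidation and C6 by a directed reduction before any ring exists. The alternative rests its absolute configuration on one untested desymmetrization and sets C6 last by substrate control. Mechanistically it is polar throughout and avoids radical intermediates.

Alternative 2: Three bonds are cut at once, C3a–C7a, C3–C2 and C2–O1, which opens both rings to the acyclic ynone A5, (R)-4-(tert-butyldimethylsilyloxy)-6,6-dimethyloct-7-yn-2-one. A low-valent metal carbonyl (Mo(CO)6 with a promoter, or Ru3(CO)12 under CO) would join the methyl ketone, the terminal alkyne and CO in a hetero-Pauson–Khand cyclocarbonylation. The product would be the silyl ether A6, (6R,7aR)-6-(tert-butyldimethylsilyloxy)-4,4,7a-trimethyl-5,6,7,7a-tetrahydrobenzofuran-2(4H)-one. Since the closure should place the C6 silyloxy group equatorial, A6 is in the 6-epi series. Desilylation to the alcohol A7, (6R,7aR)-6-hydroxy-4,4,7a-trimethyl-5,6,7,7a-tetrahydrobenzofuran-2(4H)-one, and Mitsunobu esterification with the free acid of 9 would invert C6 and give 13.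
- In its favour: no other plan creates as much in one step, namely two rings, three bonds and the butenolide at its final oxidation level with no alkene geometry to correct. A5 has one stereocentre, and the inversion both repairs the conformational bias and installs the acyl group. On convergence, atom economy and step count (about seven or eight) it is the better plan.
- Against it here: the carbonyl partner is an unactivated dialkyl ketone, the tether must close a six-membered ring and the alkyne sits next to a quaternary carbon. Cyclocarbonylations of this kind are established for aldehydes and activated ketones forming five-membered carbocycles, so the step would go beyond what is known. The C7a configuration would depend on a small conformational preference in a metallacycle. The closing Mitsunobu displacement must occur at a carbinol whose two neighbouring methylenes each adjoin a quaternary carbon, where elimination can compete.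
- Comparison: the chosen plan is longer and needs a geometry correction, but each of its stereocentres comes from a reagent-controlled reaction. Its key step extends a well-documented radical conjugate addition by a smaller margin than the cyclocarbonylation extends its precedent.

Alternative 3: The cut is the C3–C3a bond. Isophorone A8 would be elaborated to the diazo ester A9, 1-allyl 3-[(1S,5S)-1,3,3-trimethyl-5-(palmitoyloxy)cyclohexyl] 2-diazomalonate, which carries the palmitate on the secondary oxygen and the allyl diazomalonate on the tertiary oxygen. With Rh2(OAc)4 the carbenoid carbon would insert into a C3a–H bond to give the cis-fused lactone A10, allyl (3aS,6S,7aR)-4,4,7a-trimethyl-2-oxo-6-(palmitoyloxy)octahydrobenzofuran-3-carboxylate, as C3 epimers. Deallylation, decarboxylation and dehydrogenation with Pd(OAc)2 and a phosphine would then introduce the C3=C3a double bond and give 13.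
- In its favour: the carbocycle, both oxygens and the gem-dimethyl group come from a bulk chemical. Formation of γ-lactones by carbenoid C–H insertion of diazomalonates is among the best documented reactions of its kind, so on precedent for the key step this alternative is the better plan. The cis fusion is automatic, C6 and C7a are untouched, the palmitate is already in place, and the length (about eight steps) is comparable to that of the chosen plan.
- Against it here: three C–H sites are within reach of the carbenoid. These are the C3a methylene (shielded by the gem-dimethyl carbon), the C7 methylene (inductively deactivated by the neighbouring acyloxy carbon) and the C7a methyl, so site selectivity is uncertain. A8 is achiral, so the absolute configuration must come from an asymmetric epoxidation of a hindered enone or from a resolution. The product arrives one oxidation level too low and needs a dehydrogenation.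
- Comparison: both plans install the stereocentres before the key step and leave them alone during it. The alternative does so on a ring with an equally reliable relative control but without an equally simple source of absolute configuration. Its key step is better precedented but less predictable in site, whereas the radical closure has one sensible site of attack. The alternative pays with a dehydrogenation what the chosen plan pays with an isomerization.

Key step: step 9

Remark: atom labels C2 to C7a follow the benzofuranone numbering of 13 and are also used for the corresponding atoms of the open-chain compounds; 1, 4 and 9 are taken to be bought.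

## Steps

Step 1
Reactants: 1 (E)-3-methylpent-2-en-4-yn-1-ol
Product: 2 [(2S,3S)-3-ethynyl-3-methyloxiran-2-yl]methanol
Conditions: Ti(OiPr)4 (cat.), L-(+)-diethyl tartrate (cat.), t-BuOOH, 4 Å molecular sieves, CH2Cl2, −20 °C
Reagents that add atoms: tert-butyl hydroperoxide, CC(C)(C)OO
Why: Sharpless asymmetric epoxidation of a trisubstituted E allylic alcohol; with the L-(+) tartrate the oxygen should go to the face that makes C2 and C3 both S, as with geraniol (ethynyl in place of the E chain), and this sets the future C7a. The alkyne is inert to the titanium peroxide.

Step 2
Reactants: 2 [(2S,3S)-3-ethynyl-3-methyloxiran-2-yl]methanol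
Product: 3 (2R,3S)-3-ethynyl-3-methyloxirane-2-carbaldehyde
Conditions: Dess–Martin periodinane, pyridine, CH2Cl2, 0 °C
Reagents that add atoms: none
Why: Dess–Martin oxidation of a primary epoxy alcohol under buffered, non-aqueous conditions; the descriptor at C2 changes only because the formyl group now outranks C3. The volatile aldehyde is used at once.

Step 3
Reactants: 3 (2R,3S)-3-ethynyl-3-methyloxirane-2-carbaldehyde; 4 methallylmagnesium chloride
Product: 5 1-[(2S,3S)-3-ethynyl-3-methyloxiran-2-yl]-3-methylbut-3-en-1-ol (both carbinol epimers)
Conditions: THF, −78 °C; then aq. NH4Cl
Reagents that add atoms: none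
Why: Grignard 1,2-addition; at −78 °C an allylic organomagnesium should add to the aldehyde far faster than it deprotonates the alkyne or opens the epoxide. The carbinol configuration does not matter because step 4 erases it.

Step 4
Reactants: 5 1-[(2S,3S)-3-ethynyl-3-methyloxiran-2-yl]-3-methylbut-3-en-1-ol
Product: 6 1-[(2R,3S)-3-ethynyl-3-methyloxiran-2-yl]-3-methylbut-3-en-1-one
Conditions: Dess–Martin periodinane, pyridine, CH2Cl2, 0 °C
Reagents that add atoms: none
Why: Dess–Martin oxidation, chosen because it is neutral enough to leave a β,γ-unsaturated ketone unconjugated; both epimers of 5 converge on one ketone.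

Step 5
Reactants: 6 1-[(2R,3S)-3-ethynyl-3-methyloxiran-2-yl]-3-methylbut-3-en-1-one
Product: 7 (6R)-6-hydroxy-2,6-dimethyloct-1-en-7-yn-4-one
Conditions: SmI2 (2.2 equiv), THF/MeOH, −90 °C
Reagents that add atoms: none
Why: Reductive opening of an α,β-epoxy ketone by SmI2: the ketyl expels the α-oxygen and methanol protonates the samarium enolate at low temperature before elimination or retro-aldol cleavage. The C–O bond at the fully substituted carbon is untouched, so the tertiary carbinol keeps its configuration (now R because CH2 ranks below ethynyl).

Step 6
Reactants: 7 (6R)-6-hydroxy-2,6-dimethyloct-1-en-7-yn-4-one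
Product: 8 (3R,5S)-3,7-dimethyloct-7-en-1-yne-3,5-diol
Conditions: Et2BOMe, NaBH4, THF/MeOH, −78 °C; then AcOH, MeOH
Reagents that add atoms: none
Why: Narasaka–Prasad syn reduction; in the six-membered boron chelate the tertiary carbinol should place methyl equatorial and the slim ethynyl axial, and external hydride adds axially to the carbonyl. The new C–O bond is then syn to the tertiary C–O bond along the chain through the methyl group, which is the 5S (future 6S) configuration.

Step 7
Reactants: 8 (3R,5S)-3,7-dimethyloct-7-en-1-yne-3,5-diol; 9 palmitoyl chloride
Product: 10 (4S,6R)-6-hydroxy-2,6-dimethyloct-1-en-7-yn-4-yl hexadecanoate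
Conditions: pyridine, DMAP (cat.), CH2Cl2, 0 °C
Reagents that add atoms: none
Why: Chemoselective acylation of the secondary hydroxyl, the tertiary propargylic hydroxyl being far slower. The final acyl group also blocks the C6 oxygen from adding to the ynoate made in step 8.

Step 8
Reactants: 10 (4S,6R)-6-hydroxy-2,6-dimethyloct-1-en-7-yn-4-yl hexadecanoate
Product: 11 ethyl (4R,6S)-4-hydroxy-4,8-dimethyl-6-(palmitoyloxy)non-8-en-2-ynoate
Conditions: PdCl2 (cat.), CuCl2 (2 equiv), NaOAc (2 equiv), CO (1 atm), EtOH, rt
Reagents that add atoms: carbon monoxide, [C-]#[O+]; ethanol, CCO
Why: Palladium-catalysed oxidative alkoxycarbonylation of a terminal alkyne: acetate-assisted formation of an alkynylpalladium species, CO insertion and ethanolysis, with CuCl2 reoxidizing the palladium. The ethyl ester matches the ethanol used in step 9.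

Step 9
Reactants: 11 ethyl (4R,6S)-4-hydroxy-4,8-dimethyl-6-(palmitoyloxy)non-8-en-2-ynoate
Product: 12 ethyl (Z)-2-[(2R,4S)-2-hydroxy-2,6,6-trimethyl-4-(palmitoyloxy)cyclohexylidene]acetate
Conditions: Fe(acac)3 (0.5 equiv), PhSiH3 (2.5 equiv), EtOH/(CH2OH)2 (5:1), 60 °C, 0.02 M
Reagents that add atoms: none
Why: The iron hydride formed from Fe(acac)3 and PhSiH3 in ethanol transfers a hydrogen atom to the CH2 terminus of the 1,1-disubstituted alkene (Markovnikov) to give the tertiary radical at the future C4; this nucleophilic radical adds to the electron-poor β-carbon of the ynoate (future C3a), and the α-ester vinyl radical is quenched by hydrogen abstraction or by reduction and protonation in ethanol. The closest known reaction type is the iron-hydride reductive olefin coupling (hydrogen-atom-transfer-initiated Giese cyclization onto enoates and enones, used to build quaternary carbons), together with the classical 6-exo-dig cyclization of alkyl radicals onto alkynoates under stannane conditions. The single ring closes in the 6-exo-dig mode, which Baldwin's rules allow and the polarization of the ynoate reinforces, while 7-endo attack at the α-carbon is disfavoured both electronically and geometrically. No stereocentre is created: C6 and C7a are already in place, lie outside the reacting atoms and cannot epimerize under neutral radical conditions. Chemoselectivity rests on hydrogen-atom transfer to an electron-rich 1,1-disubstituted alkene (tertiary radical) being much faster than to an alkyne (vinyl radical), and on dilution, which favours ring closure over a second hydrogen transfer that would only saturate the alkene. The fully substituted carbinol carbon, the gem-dimethyl radical centre and the C6 substituent favour the folded chain, and the tertiary propargylic alcohol, which has no carbinol hydrogen, cannot isomerize to an enone. The substrate does not secure the geometry of the new alkene, because hydrogen can reach the linear vinyl radical from the C4 flank or from the almost equally encumbered C7a flank; 12 is therefore expected mixed with its E-configured geometric isomer, part of 12 may already lactonize in the flask, and the crude material is carried on because the light and acid of step 10 converge all of it.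

Step 10
Reactants: 12 ethyl (Z)-2-[(2R,4S)-2-hydroxy-2,6,6-trimethyl-4-(palmitoyloxy)cyclohexylidene]acetate
Product: 13 (−)-3-O-palmitoylloliolide, (6S,7aR)-4,4,7a-trimethyl-2-oxo-2,4,5,6,7,7a-hexahydrobenzofuran-6-yl hexadecanoate
Conditions: hν (254 nm, quartz), CF3CO2H (cat.), MeCN, rt
Reagents that add atoms: none
Why: Acid-catalysed lactonization (intramolecular transesterification) of the Z γ-hydroxy enoate closes the butenolide with loss of ethanol and touches neither stereocentre. The light serves the share of the crude material that leaves step 9 with E geometry: an enoate without γ-hydrogen cannot photodeconjugate, so excitation only rotates the double bond (photochemical E/Z isomerization), and the irreversible ring closure should drain the photostationary mixture to 13.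

## Compound list

1 | (E)-3-methylpent-2-en-4-yn-1-ol | C#C/C(C)=C/CO | starting material
2 | [(2S,3S)-3-ethynyl-3-methyloxiran-2-yl]methanol | C#C[C@]1(C)O[C@H]1CO | intermediate
3 | (2R,3S)-3-ethynyl-3-methyloxirane-2-carbaldehyde | C#C[C@]1(C)O[C@H]1C=O | intermediate
4 | methallylmagnesium chloride | CC(=C)C[Mg]Cl | starting material
5 | 1-[(2S,3S)-3-ethynyl-3-methyloxiran-2-yl]-3-methylbut-3-en-1-ol (both carbinol epimers) | C#C[C@]1(C)O[C@H]1C(O)CC(C)=C | intermediate
6 | 1-[(2R,3S)-3-ethynyl-3-methyloxiran-2-yl]-3-methylbut-3-en-1-one | C#C[C@]1(C)O[C@H]1C(=O)CC(C)=C | intermediate
7 | (6R)-6-hydroxy-2,6-dimethyloct-1-en-7-yn-4-one | C=C(C)CC(=O)C[C@@](C)(O)C#C | intermediate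
8 | (3R,5S)-3,7-dimethyloct-7-en-1-yne-3,5-diol | O[C@@H](CC(C)=C)C[C@@](C)(O)C#C | intermediate
9 | palmitoyl chloride | CCCCCCCCCCCCCCCC(=O)Cl | starting material
10 | (4S,6R)-6-hydroxy-2,6-dimethyloct-1-en-7-yn-4-yl hexadecanoate | CCCCCCCCCCCCCCCC(=O)O[C@@H](CC(C)=C)C[C@@](C)(O)C#C | intermediate
11 | ethyl (4R,6S)-4-hydroxy-4,8-dimethyl-6-(palmitoyloxy)non-8-en-2-ynoate | CCCCCCCCCCCCCCCC(=O)O[C@@H](CC(C)=C)C[C@@](C)(O)C#CC(=O)OCC | intermediate
12 | ethyl (Z)-2-[(2R,4S)-2-hydroxy-2,6,6-trimethyl-4-(palmitoyloxy)cyclohexylidene]acetate | CCCCCCCCCCCCCCCC(=O)O[C@H]1CC(C)(C)/C(=C/C(=O)OCC)[C@](C)(O)C1 | intermediate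
13 | (−)-3-O-palmitoylloliolide, (6S,7aR)-4,4,7a-trimethyl-2-oxo-2,4,5,6,7,7a-hexahydrobenzofuran-6-yl hexadecanoate | CCCCCCCCCCCCCCCC(=O)O[C@H]1CC(C)(C)C2=CC(=O)O[C@]2(C)C1 | target

## Step count and least certain steps

Total step count: 10. Longest linear sequence: 10 steps (1 to 13); 4 and 9 enter in steps 3 and 7.

Step 9 (key step). What is most likely to go wrong is premature reduction of the tertiary radical, a net hydrogenation of the alkene. Hydrogen donors are in excess, and the radical must attack an alkyne carbon next to a fully substituted centre, so ring closure may be too slow. Unselective hydrogen delivery to the vinyl radical is a second, separate weakness, which step 10 is designed to absorb. The fallback sets out from 11 and returns at 12. Markovnikov addition of HBr (33% in AcOH, CH2Cl2, −20 °C) to the 1,1-disubstituted alkene should give the tertiary bromide ethyl (4R,6R)-8-bromo-4-hydroxy-4,8-dimethyl-6-(palmitoyloxy)non-2-ynoate F1 (the descriptor at C6 changes only by priority); the electron-poor alkyne and its destabilized propargylic position should not compete at this temperature. Slow addition of (Me3Si)3SiH with AIBN in toluene at 80 °C would then generate the same tertiary radical by bromine abstraction, at a low steady concentration of hydrogen donor. A 6-exo-dig closure and hydrogen transfer from the silane should lead to 12, accompanied by its geometric isomer ethyl (E)-2-[(2R,4S)-2-hydroxy-2,6,6-trimethyl-4-(palmitoyloxy)cyclohexylidene]acetate F2 wherever the silane reaches the vinyl radical from the C7a flank. F2 need not be separated, because the irradiation of step 10 converts it into 12 in the flask.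

Step 8. What is most likely to go wrong is diversion of the palladium into chloropalladation or oxypalladation. PdCl2/CuCl2 under CO is also a cyclocarbonylation system for unsaturated alcohols, and both the propargylic hydroxyl and the alkene are present. The fallback sets out from 8 and returns at 11. Diol 8 is protected with 2,2-dimethoxypropane and PPTS as the acetonide (4R,6S)-4-ethynyl-2,2,4-trimethyl-6-(2-methylprop-2-en-1-yl)-1,3-dioxane F3. Deprotonation of the alkyne with n-BuLi in THF at −78 °C and trapping with ethyl chloroformate should give ethyl 3-[(4R,6S)-2,2,4-trimethyl-6-(2-methylprop-2-en-1-yl)-1,3-dioxan-4-yl]prop-2-ynoate F4. Aqueous acetic acid would release the diol ethyl (4R,6S)-4,6-dihydroxy-4,8-dimethylnon-8-en-2-ynoate F5, and acylation with 9 and pyridine in CH2Cl2 at −20 °C would give 11. F5 is kept away from strong base and nucleophilic catalysts, because its free C6 hydroxyl can add to the ynoate.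

Step 6. What is most likely to go wrong is poor facial selectivity in the hydride addition, because the two groups that the chelate must tell apart on the carbinol carbon (methyl and ethynyl) differ only moderately in size. The fallback sets out from 7 and returns at 10. The reduction is run as before and the 5R epimer, (3R,5R)-3,7-dimethyloct-7-en-1-yne-3,5-diol F6, is separated. A Mitsunobu reaction of F6 with palmitic acid (PPh3, DIAD, toluene, 0 °C to rt) would esterify the secondary carbinol with inversion and so give 10 directly. Both epimers thus converge, and should the selectivity run the other way, internal hydride delivery with Me4NBH(OAc)3 could make F6 the main product on purpose.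

Step 10. What is most likely to go wrong is sluggish photoisomerization of the E-configured share of the material, accompanied by photodecomposition of the butenolide under short-wavelength light, or acid-induced loss of the tertiary allylic hydroxyl. The fallback sets out from 12 and returns at 13; it serves material of either alkene geometry, because the double bond is removed. Ozonolysis (O3, CH2Cl2, −78 °C; then Me2S) would excise the exocyclic alkene and give the hydroxy ketone (1S,3R)-3-hydroxy-3,5,5-trimethyl-4-oxocyclohexyl hexadecanoate F7. Esterification of the tertiary hydroxyl with diethylphosphonoacetic acid (DCC, DMAP, CH2Cl2) would give (1R,5S)-1,3,3-trimethyl-2-oxo-5-(palmitoyloxy)cyclohexyl 2-(diethoxyphosphoryl)acetate F8. An intramolecular Horner–Wadsworth–Emmons reaction (LiCl, DBU, MeCN) would then close the butenolide to 13, with the ring enforcing the alkene geometry; the ketone has no α-hydrogen, so enolization cannot interfere.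

## Further compounds

F1 | step 9 | ethyl (4R,6R)-8-bromo-4-hydroxy-4,8-dimethyl-6-(palmitoyloxy)non-2-ynoate | CCCCCCCCCCCCCCCC(=O)O[C@@H](CC(C)(C)Br)C[C@@](C)(O)C#CC(=O)OCC
F2 | step 9 | ethyl (E)-2-[(2R,4S)-2-hydroxy-2,6,6-trimethyl-4-(palmitoyloxy)cyclohexylidene]acetate | CCCCCCCCCCCCCCCC(=O)O[C@H]1CC(C)(C)/C(=C\C(=O)OCC)[C@](C)(O)C1
F3 | step 8 | (4R,6S)-4-ethynyl-2,2,4-trimethyl-6-(2-methylprop-2-en-1-yl)-1,3-dioxane | CC1(C)O[C@@H](CC(C)=C)C[C@](C)(C#C)O1
F4 | step 8 | ethyl 3-[(4R,6S)-2,2,4-trimethyl-6-(2-methylprop-2-en-1-yl)-1,3-dioxan-4-yl]prop-2-ynoate | CC1(C)O[C@@H](CC(C)=C)C[C@](C)(C#CC(=O)OCC)O1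
F5 | step 8 | ethyl (4R,6S)-4,6-dihydroxy-4,8-dimethylnon-8-en-2-ynoate | O[C@@H](CC(C)=C)C[C@@](C)(O)C#CC(=O)OCC
F6 | step 6 | (3R,5R)-3,7-dimethyloct-7-en-1-yne-3,5-diol | O[C@H](CC(C)=C)C[C@@](C)(O)C#C
F7 | step 10 | (1S,3R)-3-hydroxy-3,5,5-trimethyl-4-oxocyclohexyl hexadecanoate | CCCCCCCCCCCCCCCC(=O)O[C@H]1CC(C)(C)C(=O)[C@](C)(O)C1
F8 | step 10 | (1R,5S)-1,3,3-trimethyl-2-oxo-5-(palmitoyloxy)cyclohexyl 2-(diethoxyphosphoryl)acetate | CCCCCCCCCCCCCCCC(=O)O[C@H]1CC(C)(C)C(=O)[C@](C)(OC(=O)CP(=O)(OCC)OCC)C1
A1 | alternative 1 | 2-(4-hydroxy-2,6-dimethylphenyl)acetic acid | Cc1cc(O)cc(C)c1CC(=O)O
A2 | alternative 1 | 2-(1-methoxy-2,6-dimethyl-4-oxocyclohexa-2,5-dien-1-yl)acetic acid | COC1(CC(=O)O)C(C)=CC(=O)C=C1C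
A3 | alternative 1 | (3aR,7aR)-3a-methoxy-4,7a-dimethyl-3,3a,7,7a-tetrahydrobenzofuran-2,6-dione | O=C1C=C(C)[C@]2(OC)CC(=O)O[C@]2(C)C1
A4 | alternative 1 | (7aR)-4,4,7a-trimethyl-4,5,7,7a-tetrahydrobenzofuran-2,6-dione | O=C1CC(C)(C)C2=CC(=O)O[C@]2(C)C1
A5 | alternative 2 | (R)-4-(tert-butyldimethylsilyloxy)-6,6-dimethyloct-7-yn-2-one | CC(=O)C[C@H](O[Si](C)(C)C(C)(C)C)CC(C)(C)C#C
A6 | alternative 2 | (6R,7aR)-6-(tert-butyldimethylsilyloxy)-4,4,7a-trimethyl-5,6,7,7a-tetrahydrobenzofuran-2(4H)-one | CC(C)(C)[Si](C)(C)O[C@@H]1CC(C)(C)C2=CC(=O)O[C@]2(C)C1
A7 | alternative 2 | (6R,7aR)-6-hydroxy-4,4,7a-trimethyl-5,6,7,7a-tetrahydrobenzofuran-2(4H)-one | O[C@@H]1CC(C)(C)C2=CC(=O)O[C@]2(C)C1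
A8 | alternative 3 | isophorone (3,5,5-trimethylcyclohex-2-en-1-one) | CC1=CC(=O)CC(C)(C)C1
A9 | alternative 3 | 1-allyl 3-[(1S,5S)-1,3,3-trimethyl-5-(palmitoyloxy)cyclohexyl] 2-diazomalonate | CCCCCCCCCCCCCCCC(=O)O[C@H]1CC(C)(C)C[C@](C)(OC(=O)C(=[N+]=[N-])C(=O)OCC=C)C1
A10 | alternative 3 | allyl (3aS,6S,7aR)-4,4,7a-trimethyl-2-oxo-6-(palmitoyloxy)octahydrobenzofuran-3-carboxylate | CCCCCCCCCCCCCCCC(=O)O[C@H]1CC(C)(C)[C@@H]2C(C(=O)OCC=C)C(=O)O[C@]2(C)C1
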